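X is charged more heavily than L in this flask, and that gap is what to reckon with. Call L's charge as a fraction of X's charge the poison share 0.168.

common to all: E 0.10 M; X 0.038 mol%; L 6.4 µM

| flask | G | remark |
|---|---|---|
| zeta | 0.087 mM | run made earlier |
| theta | 0.20 mM | run made earlier |
| flask | 0.13 mM |  |

| run | time / h | J / % | E / % |
|---|---|---|---|
| zeta | 1.50 | 5.6 | 93.0 |
| zeta | 5.00 | 23.8 | 77.8 |
| zeta | 8.00 | 32.9 | 67.2 |
| zeta | 12.0 | 47.0 | 55.2 |
| zeta | 20.0 | 64.7 | 34.3 |
| zeta | 25.0 | 73.5 | 28.0 |
| zeta | 30.0 | 79.2 | 20.0 |
| theta | 4.00 | 12.8 | 87.7 |
| theta | 8.00 | 24.4 | 76.3 |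
| theta | 12.0 | 33.2 | 67.2 |
| theta | 15.0 | 41.0 | 59.4 |
| theta | 20.0 | 51.8 | 47.7 |
| theta | 25.0 | 60.4 | 41.3 |
| theta | 30.0 | 67.3 | 32.5 |

(each reading ± 1 percentage point)

- apparent order in X when 30 % of the E are converted (percent change of the rate of making J for one percent more X charged)

- the numbers in the tables scatter by 1 percentage point (one standard deviation)
- no earlier run changes the charge of X; that part of a forecast is a guess

Neither earlier run varied X or L, so the readings can't show whether L touches X. In both runs, though, E falls by a steady factor per hour from the first reading on, so I read no slow loss of X during the run. That leaves two extremes that can be solved in the head: L stays idle, or L acts as a stoichiometric poison and takes X mole for mole before the first reading. In the second case the working X is the charge minus L, so one percent more X is 1.20 percent more working X. I carry the forecast's 1.05, its order with X depleting free G, over to both cases as my own assumption.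

| Version of the flask | Share of X taken by L | Order in X |
|---|---|---|
| L idle | 0 | 1.05 |
| L a poison | 0.168 | 1.20 times 1.05 |

The real flask must lie between these rows, and I would commit to the row where L is a poison. The forecast gives 0.9, on the ground that “the order could fall well below 1”.

The flask gives 1.3.

    E + X → J + X, rate k1*[E]^1.5*[X]/(1 + ([E]/Kh1)^1.5) (0.0700 M, k = 300 M⁻¹·⁵ min⁻¹)
    X + L → D (k = 2600 M⁻¹ min⁻¹)
    X + G ⇌ Z, settled at all times (K = 5800 M⁻¹)

In this flask L is down to 0.0124 % of its charge after 3.00 h. After 8.37 h, at the conversion asked about, D holds 16.8 % of the catalyst, so the poison share of 0.168 stands in this flask as D. Added X enters a pool already reduced by that share, and this raises the order in this flask. The simulated run of this flask without the turning of X + L into D shows the effect: the order there is 1.0, against 1.3 with it.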